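## Structural features

The target is an ent-labdane (labdane numbering throughout). It is a trans-fused octahydronaphthalene: ring A (C1–C5, C10) carries the gem-dimethyl group on C4, and ring B (C5–C10) carries the angular methyl C20 on quaternary C10, a cis C6=C7 double bond, the methyl ester C17 on C8 and a two-carbon tether (C11–C12) on C9. The tether ends in a trisubstituted (E)-enoate C13=C14–C15O2Me, whose C13 also bears the acetoxymethyl carbon C16, trans to the ester. Four stereocentres are contiguous along C5–C10–C9–C8 (5R,8S,9R,10S): H5 and H9 are axial on the face opposite C20, and the C8 ester and the C9 chain are both equatorial and trans to each other. Several groups are fragile: the C8 ester is β,γ to C6=C7 and can slip into conjugation or epimerise with base, the allylic acetate is labile to base and to zerovalent palladium, and isomerisation of C13=C14 would let the C16 oxygen close a butenolide on C15. The real difficulty is the enantioselective construction of quaternary C10, wedged between C1, C9 and the C4-bearing C5, together with placing the ring B alkene at C6=C7 out of conjugation with the ester. The three tertiary centres are a lesser problem, because each sits in its thermodynamically preferred orientation on the trans-decalin chair and can be left to equilibration while C6 is a ketone and C11 an aldehyde. The key step exploits the fact that ring B holds C10 next to C9–C8 and an sp2 C6: C7=C6–C5=C10 is a 2-silyloxydiene hidden in a trimethylcyclohexene (ring A), and C8–C9 is a two-carbon alkyne carrying the ester and a formyl group.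

## Logic of the disconnections

19 ⇒ 18. The O–acyl bond at C16 is cut. The acetate goes on last because an allylic acetate next to a vinyl–palladium bond, in aqueous base, would be at risk in the coupling that precedes it. The forward step is a plain acylation of a primary alcohol.

18 ⇒ 15 + 16. The sp3–sp2 bond C12–C13 is cut. This separates the whole decalin from the C13–C16 unit and moves the enoate geometry into a small halide (16), where it is easy to fix. The forward step needs hydroboration of the vinyl group of 15 in preference to the ring alkene, and a coupling base mild enough to leave the C8 ester alone.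

16 ⇒ 6. The C13–I bond is cut. Anti addition of HI across an ynoate sets the (Z)-iodide, and 6 is the same alkyne that also supplies 7.

15 ⇒ 14 ⇒ 12. The C6–H bond is traced back to C6–OTf and then to the C6 ketone. The position of the alkene then rests on one regioselective enolisation toward C7. Base-sensitive side-chain functionality is kept out of this stage.

12 ⇒ 11. The C11=C12 bond is cut to the aldehyde. The formyl group is the handle that makes C9 epimerisable, so it must still be present when the stereocentres are set and be converted only afterwards. The forward step must olefinate the aldehyde in the presence of the hindered C6 ketone.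

11 ⇒ 10 ⇒ 8. The C–H bonds at C5, C8 and C9 are removed: C8 and C9 go back to the C8=C9 ene-dicarbonyl and C5 to the silyl enol ether. Three stereocentres are thereby reduced to a single one (C10), and the forward direction only has to reach the thermodynamic all-equatorial trans-decalin.

8 ⇒ 5 + 7. The bonds C7–C8 and C9–C10 are cut, which opens ring B and removes the only remaining stereocentre. The forward [4+2] must engage a diene whose C10 terminus is fully substituted, be regioselective (C7 to C8) and select one face at C10. The connectivities of 5, 7 and 8 are sound as drawn. The descriptor of 8 is 8aR; this is the same spatial arrangement at C10 as 10S in 19, and the letter differs only because C9 outranks C5 in 8. In 5 the unsubstituted CH2 terminus is C7 and the silyloxy group sits on C6.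

5 ⇒ 3 ⇒ 2 ⇒ 1. The O–Si bond, the carbonyl oxidation level and the C6–C7 bond are cut in turn. The enolisation of 3 is specified as kinetic (amide base) so that only the cross-conjugated dienol ether forms.

7 ⇒ 6. The formyl group is taken back to the primary alcohol. This reaches 7 in one step from a catalogue compound, where C-acylation of a propargylic alcohol would need O-protection and deprotection. The labile ynal can be used as a fresh dried solution.

## Other disconnections considered

Alternative 1: The C8–C9 bond is cut from the other side. Ring B is opened to the trans-fused δ-lactone A2, in which oxygen links C11 to C6 and C6 carries a (Z)-acrylate (C7=C8–C17).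
- Forward step: enolisation of A2 to its silyl ketene acetal (C9=C11) and Ireland–Claisen rearrangement, through the boat transition state imposed by the two-carbon C10–C5 bridge, would form C8–C9, break C6–O and give acid A1 with C6=C7 already in place.
- In its favour: C8, C9 and the alkene position are fixed in one stereospecific sigmatropic event. No enolate regiochemistry, no triflate reduction and no base equilibration are needed, and C11 and C17 emerge differentiated as acid and ester. On all of these points it is better than the chosen plan.
- Against it: A2 already contains C5, C6 and the quaternary C10, so the hardest problem is only moved into the precursor. That precursor needs its own asymmetric quaternary-carbon construction and probably eight to ten steps. The lactone must be enolised next to an acrylate (a Michael acceptor with an acidic γ-hydrogen at C6), and its enolate can add 5-exo to C7. The bond to neopentyl C9 must form in a boat with the ester turned inward.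
- Comparison: after A1 the acid has to be reduced and methylenated to reach 15, which costs about as many steps as the two it saves. The stereochemical course is as predictable as that of the cycloaddition. Overall it is the longer route.

Alternative 2: The bonds C5–C10 and C8–C9 are cut, so that both rings fall away to the acyclic trienal A4.
- Forward step: an intramolecular Diels–Alder reaction of the 1,7,9-decatriene type. The (E)-enal C9=C10 adds across the (Z)-silyloxydiene C5=C6–C7=C8 under the same kind of chiral oxazaborolidinium catalyst as in step 5 and would give A3.
- In its favour: four stereocentres and two rings arise in one step, and the trans ring fusion is set kinetically. An enal is a better-precedented dienophile for this catalyst class than an ynal. The enol ether appears directly at C6=C7, so a regiospecific enol ether to enol triflate exchange would replace the kinetic enolisation of step 9. These are real advantages over the chosen plan.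
- Against it: the C5–C10 bond must form between a diene terminus attached to quaternary C4 and the fully substituted β-carbon of the enal, which is more congested than the bond formed in step 5. The ester on the diene terminus lowers the diene HOMO. A4 is a sensitive acyclic compound of roughly eight to ten linear steps, against three steps for 5 and one for 7.
- Comparison: A3 has the C8 ester axial, so a base epimerisation is still required; here the two plans are equal. The sequence after the key step would be slightly shorter than in the chosen plan, the sequence before it much longer.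

Alternative 3: The bonds C7–C8 and C8–C9 are cut. C8 with its ester is a one-carbon unit (diazo ester A7) inserted into the enantiopure hydrindanone A6.
- Forward step: Lewis-acid-catalysed addition of A7 to the C9 ketone, 1,2-shift of the less substituted, allylic C7 methylene and loss of N2 would expand the five-membered ring to the β-keto ester A5.
- In its favour: C10 and the absolute configuration come from an enantiopure ketone, with no untested asymmetric catalysis on a hindered diene; on this point it is better than the chosen plan. The expansion is mild and catalytic, with a known preference for migration of the less substituted carbon. The enol triflate of A5 would allow C11 to be attached by cross-coupling.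
- Against it: A5 has its alkene at C5=C6, no hydrogen on C5 and a ketone at C9. Moving the alkene to C6=C7 while installing a trans H5 has no direct solution, and coupling at C9 leaves a tetrasubstituted C8=C9 enoate whose reduction must set two centres. The ketone of A6 is neopentyl, its β,γ-alkene can conjugate under Lewis acid, and A6 itself needs a multi-step enantioselective synthesis.
- Comparison: the two plans are equal in leaving C8 and C9 to later thermodynamic or reductive control. The chosen plan is shorter after the key step and places the C6 functionality exactly where the alkene is needed.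

Key step: step 5

Remark: with an alkyne dienophile the sense of induction by the boron catalyst cannot be assigned with certainty; the (S)-prolinol-derived catalyst is written, and its (R)-antipode is to be used with no other change if a test run shows the opposite sense.

## Route

Step 1
Reactants: 1 β-cyclocitral (2,6,6-trimethylcyclohex-1-ene-1-carbaldehyde)
Product: 2 1-(2,6,6-trimethylcyclohex-1-en-1-yl)ethan-1-ol (racemic)
Conditions: MeMgBr, Et2O, 0 °C→rt; aq. NH4Cl
Reagents that add atoms: methylmagnesium bromide, C[Mg]Br
Why: Grignard 1,2-addition to a hindered, non-enolisable aldehyde; the carbinol centre is racemic and is removed again in step 2.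

Step 2
Reactants: 2 1-(2,6,6-trimethylcyclohex-1-en-1-yl)ethan-1-ol
Product: 3 1-(2,6,6-trimethylcyclohex-1-en-1-yl)ethan-1-one
Conditions: Dess–Martin periodinane, CH2Cl2, 0 °C→rt
Reagents that add atoms: none
Why: Hypervalent-iodine (Dess–Martin) oxidation of a secondary allylic alcohol under non-acidic conditions, so the tetrasubstituted alkene does not migrate.

Step 3
Reactants: 3 1-(2,6,6-trimethylcyclohex-1-en-1-yl)ethan-1-one
Product: 5 tert-butyl(dimethyl){[1-(2,6,6-trimethylcyclohex-1-en-1-yl)ethenyl]oxy}silane, via lithium enolate 4 (not isolated)
Conditions: LiN(iPr)2, THF, −78 °C; then TBSOTf, −78→0 °C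
Reagents that add atoms: tert-butyldimethylsilyl trifluoromethanesulfonate, CC(C)(C)[Si](C)(C)OS(=O)(=O)C(F)(F)F
Why: Kinetic deprotonation of the acetyl methyl group (the only α-hydrogens; the twisted enone disfavours γ-deprotonation at C20 or C1) and O-silylation of the cross-conjugated enolate give the 2-silyloxydiene.

Step 4
Reactants: 6 methyl 4-hydroxybut-2-ynoate
Product: 7 methyl 4-oxobut-2-ynoate
Conditions: activated MnO2, CH2Cl2, rt; filtered, dried (4 Å sieves), used at once as a titrated solution
Reagents that add atoms: none
Why: Heterogeneous MnO2 oxidation of a propargylic alcohol stops at the aldehyde and leaves only an insoluble residue, so the polymerisable ynal is never concentrated or exposed to acid or base.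

Step 5
Reactants: 5 tert-butyl(dimethyl){[1-(2,6,6-trimethylcyclohex-1-en-1-yl)ethenyl]oxy}silane; 7 methyl 4-oxobut-2-ynoate
Product: 8 methyl (8aR)-4-[(tert-butyldimethylsilyl)oxy]-1-formyl-5,5,8a-trimethyl-3,5,6,7,8,8a-hexahydronaphthalene-2-carboxylate
Conditions: (S)-1-(2-methylphenyl)-3,3-diphenyltetrahydro-1H,3H-pyrrolo[1,2-c][1,3,2]oxazaborole (20 mol %), HNTf2 (18 mol %), CH2Cl2, −78→−40 °C; Et3N quench
Reagents that add atoms: none
Why: Proposed new method: an oxazaborolidinium-catalysed enantioselective [4+2] addition has not been shown on a diene whose reacting terminus is fully substituted as C10 is in 5, and the closest known reaction types are the thermal Diels–Alder additions of 2,6,6-trimethyl-1-vinylcyclohexenes to acetylenic esters and the oxazaborolidinium-catalysed cycloadditions of 2-silyloxydienes and of acetylenic carbonyl dienophiles, which this step combines. The boron binds the formyl oxygen of 7, which lowers the LUMO of the conjugated π bond and makes C8, the carbon β to the formyl group, the most electrophilic position, whereas the ester is the weaker Lewis base and stays unbound. The electron-rich CH2 terminus C7 of the silyl dienol ether bonds to C8 first in a concerted but strongly asynchronous [4π+2π] addition, and formation of C9–C10 completes the event. Ring B is closed by this intermolecular cycloaddition, suprafacial on the diene, and in the stepwise limit the second bond is a six-membered ring closure of the boron allenolate carbon C9 onto the silyloxyallyl cation terminus C10; ring A is carried in unchanged. C10 is the only stereocentre formed and it is controlled by the catalyst: the aryl groups on the bound oxazaborolidinium screen one side of the coordinated ynal, and the diene has to approach with its bulky trimethylcyclohexene end turned away from the boron centre, so one face of C10 is selected. Regioselectivity (formyl on C9, ester on C8) is secured by the silyloxy group on C6 acting together with selective activation of the aldehyde, and preference for cycloaddition over a Mukaiyama-type addition to the formyl carbon rests on the bulk of the silyl group and the low temperature. Quaternary C10 rules out aromatisation of the 1,4-cyclohexadiene 8.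

Step 6
Reactants: 8 methyl (8aR)-4-[(tert-butyldimethylsilyl)oxy]-1-formyl-5,5,8a-trimethyl-3,5,6,7,8,8a-hexahydronaphthalene-2-carboxylate
Product: 10 methyl (8aS)-1-formyl-5,5,8a-trimethyl-4-oxodecahydronaphthalene-2-carboxylate (C1/C2/C4a epimer mixture), via silyl enol ether aldehyde 9 (not isolated)
Conditions: Zn dust, AcOH–THF, 0 °C→rt; filtered; then 1 M aq. HCl, rt
Reagents that add atoms: none
Why: Zinc in acetic acid reduces the ene-1,4-dicarbonyl unit (C8=C9 between formyl and ester) by electron transfer and protonation, a dissolving-metal conjugate reduction that spares the isolated enol ether, the ester and the aldehyde; aqueous acid then hydrolyses the silyl enol ether with protonation at C5. The configurations at C5, C8 and C9 are left open here and are set in step 7.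

Step 7
Reactants: 10 methyl (8aS)-1-formyl-5,5,8a-trimethyl-4-oxodecahydronaphthalene-2-carboxylate (epimer mixture)
Product: 11 methyl (1R,2S,4aR,8aS)-1-formyl-5,5,8a-trimethyl-4-oxodecahydronaphthalene-2-carboxylate
Conditions: NaOMe (0.3 equiv), MeOH, 0 °C→rt; AcOH quench
Reagents that add atoms: none
Why: Base-mediated epimerisation under thermodynamic control: C5 (α to the C6 ketone), C8 (α to the ester) and C9 (α to the aldehyde) enolise reversibly and settle in the trans-fused chair with H5 and H9 axial and the C8 ester and C9 formyl group equatorial, the ester thereby avoiding the 1,3-diaxial contact with C20. Quaternary C10 cannot epimerise and anchors the other three centres.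

Step 8
Reactants: 11 methyl (1R,2S,4aR,8aS)-1-formyl-5,5,8a-trimethyl-4-oxodecahydronaphthalene-2-carboxylate
Product: 12 methyl (1R,2S,4aR,8aS)-1-ethenyl-5,5,8a-trimethyl-4-oxodecahydronaphthalene-2-carboxylate
Conditions: Ph3PCH3Br, KN(SiMe3)2, THF, 0 °C; then 11, −78→0 °C
Reagents that add atoms: methyltriphenylphosphonium bromide, C[P+](c1ccccc1)(c1ccccc1)c1ccccc1.[Br-]
Why: Wittig methylenation: the non-stabilised ylide attacks the aldehyde much faster than the C6 ketone, which is screened by C5 and the C4 methyl groups. C9 already has its thermodynamic configuration, so reversible enolisation by the ylide cannot change it, and after this step C9 can no longer epimerise.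

Step 9
Reactants: 12 methyl (1R,2S,4aR,8aS)-1-ethenyl-5,5,8a-trimethyl-4-oxodecahydronaphthalene-2-carboxylate
Product: 14 methyl (1R,2R,4aR,8aS)-1-ethenyl-5,5,8a-trimethyl-4-{[(trifluoromethyl)sulfonyl]oxy}-1,2,4a,5,6,7,8,8a-octahydronaphthalene-2-carboxylate, via potassium enolate 13 (not isolated)
Conditions: KN(SiMe3)2, THF, −78 °C; then N-(5-chloropyridin-2-yl)triflimide, −78 °C
Reagents that add atoms: N-(5-chloropyridin-2-yl)-1,1,1-trifluoro-N-[(trifluoromethyl)sulfonyl]methanesulfonamide, FC(F)(F)S(=O)(=O)N(c1ccc(Cl)cn1)S(=O)(=O)C(F)(F)F
Why: Kinetic enolate formation and O-sulfonylation: the bulky amide removes a proton from the C7 methylene faster than from the shielded C5 methine or the less acidic ester α-position C8, and the reactive pyridyl triflimide traps the enolate at −78 °C before proton transfer can scramble it. This fixes the future alkene at C6=C7.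

Step 10
Reactants: 14 methyl (1R,2R,4aR,8aS)-1-ethenyl-5,5,8a-trimethyl-4-{[(trifluoromethyl)sulfonyl]oxy}-1,2,4a,5,6,7,8,8a-octahydronaphthalene-2-carboxylate
Product: 15 methyl (1R,2S,4aR,8aS)-1-ethenyl-5,5,8a-trimethyl-1,2,4a,5,6,7,8,8a-octahydronaphthalene-2-carboxylate
Conditions: Pd(OAc)2 (5 mol %), PPh3, HCO2H, Bu3N, DMF, 60 °C
Reagents that add atoms: none
Why: Palladium-catalysed formate reduction of an enol triflate: oxidative addition to zerovalent palladium, exchange of triflate for formate, loss of CO2 and reductive elimination replace OTf by H without moving the double bond. The tertiary amine is too weak a base to conjugate the β,γ-unsaturated ester, and the monosubstituted vinyl group is inert.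

Step 11
Reactants: 6 methyl 4-hydroxybut-2-ynoate
Product: 16 methyl (2Z)-4-hydroxy-3-iodobut-2-enoate
Conditions: LiI, AcOH, MeCN, 70 °C
Reagents that add atoms: lithium iodide, [Li+].[I-]
Why: Conjugate hydroiodination of an ynoate: iodide adds at C3 (β to the ester) and the allenoate is protonated anti to iodine, which gives the (Z)-β-iodo enoate. The hydroxymethyl group ends trans to the ester and cannot lactonise.

Step 12
Reactants: 15 methyl (1R,2S,4aR,8aS)-1-ethenyl-5,5,8a-trimethyl-1,2,4a,5,6,7,8,8a-octahydronaphthalene-2-carboxylate; 16 methyl (2Z)-4-hydroxy-3-iodobut-2-enoate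
Product: 18 methyl (1R,2S,4aR,8aS)-1-[(3E)-3-(hydroxymethyl)-5-methoxy-5-oxopent-3-en-1-yl]-5,5,8a-trimethyl-1,2,4a,5,6,7,8,8a-octahydronaphthalene-2-carboxylate, via B-alkyl-9-BBN adduct 17 (not isolated)
Conditions: 9-BBN, THF, 0 °C→rt; then 16, PdCl2(dppf)·CH2Cl2 (5 mol %), AsPh3, aq. K3PO4, THF–DMF, rt
Reagents that add atoms: none
Why: Hydroboration followed by B-alkyl Suzuki–Miyaura coupling: 9-BBN adds anti-Markovnikov to the monosubstituted alkene and ignores the cis-disubstituted ring alkene and the esters. The primary alkylborane transfers to the vinylpalladium formed from 16 with retention of alkene geometry, placing C12 cis and C16 trans to the ester, and aqueous phosphate at room temperature is too mild to conjugate or epimerise the C8 ester.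

Step 13
Reactants: 18 methyl (1R,2S,4aR,8aS)-1-[(3E)-3-(hydroxymethyl)-5-methoxy-5-oxopent-3-en-1-yl]-5,5,8a-trimethyl-1,2,4a,5,6,7,8,8a-octahydronaphthalene-2-carboxylate
Product: 19 methyl (1R,2S,4aR,8aS)-1-[(3E)-3-(acetoxymethyl)-5-methoxy-5-oxopent-3-en-1-yl]-5,5,8a-trimethyl-1,2,4a,5,6,7,8,8a-octahydronaphthalene-2-carboxylate (CNP0190145.1)
Conditions: Ac2O, pyridine, DMAP (cat.), CH2Cl2, 0 °C
Reagents that add atoms: acetic anhydride, CC(=O)OC(C)=O
Why: DMAP-catalysed acylation of the primary allylic alcohol; no stereocentre or alkene is touched.

## Compound list

1 | β-cyclocitral (2,6,6-trimethylcyclohex-1-ene-1-carbaldehyde) | CC1=C(C=O)C(C)(C)CCC1 | starting material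
2 | 1-(2,6,6-trimethylcyclohex-1-en-1-yl)ethan-1-ol (racemic) | CC(O)C1=C(C)CCCC1(C)C | intermediate
3 | 1-(2,6,6-trimethylcyclohex-1-en-1-yl)ethan-1-one | CC(=O)C1=C(C)CCCC1(C)C | intermediate
4 | lithium 1-(2,6,6-trimethylcyclohex-1-en-1-yl)ethen-1-olate | C=C(O[Li])C1=C(C)CCCC1(C)C | intermediate
5 | tert-butyl(dimethyl){[1-(2,6,6-trimethylcyclohex-1-en-1-yl)ethenyl]oxy}silane | C=C(O[Si](C)(C)C(C)(C)C)C1=C(C)CCCC1(C)C | intermediate
6 | methyl 4-hydroxybut-2-ynoate | COC(=O)C#CCO | starting material
7 | methyl 4-oxobut-2-ynoate | COC(=O)C#CC=O | intermediate
8 | methyl (8aR)-4-[(tert-butyldimethylsilyl)oxy]-1-formyl-5,5,8a-trimethyl-3,5,6,7,8,8a-hexahydronaphthalene-2-carboxylate | O=CC1=C(C(=O)OC)CC(O[Si](C)(C)C(C)(C)C)=C2C(C)(C)CCC[C@@]12C | intermediate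
9 | methyl (8aS)-4-[(tert-butyldimethylsilyl)oxy]-1-formyl-5,5,8a-trimethyl-1,2,3,5,6,7,8,8a-octahydronaphthalene-2-carboxylate (mixture of epimers at C1 and C2 of the ring, i.e. labdane C9 and C8) | O=CC1C(C(=O)OC)CC(O[Si](C)(C)C(C)(C)C)=C2C(C)(C)CCC[C@@]12C | intermediate
10 | methyl (8aS)-1-formyl-5,5,8a-trimethyl-4-oxodecahydronaphthalene-2-carboxylate (mixture of epimers at C1, C2 and C4a, i.e. labdane C9, C8 and C5) | O=CC1C(C(=O)OC)CC(=O)C2C(C)(C)CCC[C@@]12C | intermediate
11 | methyl (1R,2S,4aR,8aS)-1-formyl-5,5,8a-trimethyl-4-oxodecahydronaphthalene-2-carboxylate (trans-fused; formyl and ester equatorial, trans) | O=C[C@@H]1[C@@H](C(=O)OC)CC(=O)[C@@H]2C(C)(C)CCC[C@@]12C | intermediate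
12 | methyl (1R,2S,4aR,8aS)-1-ethenyl-5,5,8a-trimethyl-4-oxodecahydronaphthalene-2-carboxylate | C=C[C@@H]1[C@@H](C(=O)OC)CC(=O)[C@@H]2C(C)(C)CCC[C@@]12C | intermediate
13 | potassium 6(7)-enolate of 12 (O–K on labdane C6, C6=C7; C5, C8, C9 and C10 as in 12) | C=C[C@@H]1[C@@H](C(=O)OC)C=C(O[K])[C@@H]2C(C)(C)CCC[C@@]12C | intermediate
14 | methyl (1R,2R,4aR,8aS)-1-ethenyl-5,5,8a-trimethyl-4-{[(trifluoromethyl)sulfonyl]oxy}-1,2,4a,5,6,7,8,8a-octahydronaphthalene-2-carboxylate | C=C[C@@H]1[C@@H](C(=O)OC)C=C(OS(=O)(=O)C(F)(F)F)[C@@H]2C(C)(C)CCC[C@@]12C | intermediate
15 | methyl (1R,2S,4aR,8aS)-1-ethenyl-5,5,8a-trimethyl-1,2,4a,5,6,7,8,8a-octahydronaphthalene-2-carboxylate | C=C[C@@H]1[C@@H](C(=O)OC)C=C[C@@H]2C(C)(C)CCC[C@@]12C | intermediate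
16 | methyl (2Z)-4-hydroxy-3-iodobut-2-enoate | COC(=O)/C=C(\I)CO | intermediate
17 | methyl (1R,2S,4aR,8aS)-1-[2-(9-borabicyclo[3.3.1]nonan-9-yl)ethyl]-5,5,8a-trimethyl-1,2,4a,5,6,7,8,8a-octahydronaphthalene-2-carboxylate | C1CCC2CCCC1B2CC[C@@H]3[C@@H](C(=O)OC)C=C[C@@H]4C(C)(C)CCC[C@@]34C | intermediate
18 | methyl (1R,2S,4aR,8aS)-1-[(3E)-3-(hydroxymethyl)-5-methoxy-5-oxopent-3-en-1-yl]-5,5,8a-trimethyl-1,2,4a,5,6,7,8,8a-octahydronaphthalene-2-carboxylate | COC(=O)/C=C(\CC[C@@H]1[C@@H](C(=O)OC)C=C[C@@H]2C(C)(C)CCC[C@@]12C)CO | intermediate
19 | methyl (1R,2S,4aR,8aS)-1-[(3E)-3-(acetoxymethyl)-5-methoxy-5-oxopent-3-en-1-yl]-5,5,8a-trimethyl-1,2,4a,5,6,7,8,8a-octahydronaphthalene-2-carboxylate (CNP0190145.1) | COC(=O)/C=C(\CC[C@@H]1[C@@H](C(=O)OC)C=C[C@@H]2C(C)(C)CCC[C@@]12C)COC(C)=O | target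

## Step count and least certain steps

Total: 13 steps. Longest linear sequence: 11 steps (from 1 through steps 1, 2, 3, 5, 6, 7, 8, 9, 10, 12 and 13). Steps 4 and 11 are single-step branches from 6.

Step 5 (key step, the one step labelled as a proposed new method).
- What may go wrong: the cycloaddition may be slow, because the diene can only reach a planar s-cis geometry with C20 turned inward and the silyloxy group pressed against the C4 methyls. Slow reaction would let protodesilylation of 5, Mukaiyama-type addition to the formyl carbon or acid-induced polymerisation of 7 take over.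
- Facial selectivity may also be poor: with an alkyne the enantiomer formed depends both on which side of the bound ynal is attacked and on how the diene is oriented, and no endo rule enforces either.
- Fallback (known chemistry): setting out from 5 and 7, the cycloaddition is run without chiral control, thermally in toluene at 60–80 °C or promoted by Me2AlCl at −78 °C. This is established for 2,6,6-trimethyl-1-vinylcyclohexenes with acetylenic esters and for 2-silyloxydienes with ynals. It gives the racemate, that is 8 together with its mirror image methyl (8aS)-4-[(tert-butyldimethylsilyl)oxy]-1-formyl-5,5,8a-trimethyl-3,5,6,7,8,8a-hexahydronaphthalene-2-carboxylate F1. The enantiomers are separated by preparative chromatography on a chiral stationary phase, and the route is rejoined at 8.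

Step 6.
- What may go wrong: electron transfer to the tetrasubstituted alkene may be incomplete, the formyl group may be over-reduced or coupled reductively, and acid may move the C5=C6 enol ether double bond before the reduction is over.
- Fallback: the approach changes from electron transfer in acid to hydride conjugate addition under neutral conditions. Setting out from 8, stoichiometric [(Ph3P)CuH]6 in wet toluene at room temperature delivers hydride to the ene-dicarbonyl and gives 9, which is then isolated and hydrolysed with 1 M HCl in THF. The route is rejoined at 10; this fallback makes no compound outside the list (F0).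

Step 7.
- What may go wrong: convergence at C5 may be incomplete, because the equatorial C4 methyl group is nearly eclipsed with the C6 carbonyl in the trans-fused ketone and a cis-fused epimer may persist at equilibrium. Material may also be lost through base-induced retro-Michael opening of the C8–C9 bond.
- Fallback: control at C5 changes from thermodynamic to kinetic. Setting out from 9 (isolated by stopping step 6 before the acid stage), C8 and C9 are equilibrated on the intact enol ether with DBU, or with catalytic NaOMe at 0 °C. This gives methyl (1R,2S,8aS)-4-[(tert-butyldimethylsilyl)oxy]-1-formyl-5,5,8a-trimethyl-1,2,3,5,6,7,8,8a-octahydronaphthalene-2-carboxylate F2, in which no ketone is present and retro-Michael cleavage is impossible. Cold 1 M HCl in THF then protonates C5 from the face opposite C20 without later exposure of the ketone to base. The route is rejoined at 11.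

Step 9.
- What may go wrong: regiocontrol of enolisation may be lost through proton transfer to the C5=C6 enolate or to the ester enolate at C8, the latter also epimerising C8.
- Fallback: the alkene is made by reduction and syn-elimination instead of through an enolate. Setting out from 12, NaBH4 in MeOH at 0 °C delivers hydride from the face opposite C20 and the axial C4 methyl group and gives the axial alcohol methyl (1R,2S,4S,4aR,8aS)-1-ethenyl-4-hydroxy-5,5,8a-trimethyldecahydronaphthalene-2-carboxylate F3. Dehydration with methyl N-(triethylammoniosulfonyl)carbamate (Burgess reagent) in benzene at 50 °C is a syn-elimination; the only hydrogen cis to the axial leaving group is on C7, H5 being trans-diaxial, so only the C6=C7 alkene can form. The route is rejoined at 15, bypassing 13 and 14.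

## Further compounds

F1 | step 5 | methyl (8aS)-4-[(tert-butyldimethylsilyl)oxy]-1-formyl-5,5,8a-trimethyl-3,5,6,7,8,8a-hexahydronaphthalene-2-carboxylate (enantiomer of 8) | O=CC1=C(C(=O)OC)CC(O[Si](C)(C)C(C)(C)C)=C2C(C)(C)CCC[C@]12C
F0 | step 6 | none | none
F2 | step 7 | methyl (1R,2S,8aS)-4-[(tert-butyldimethylsilyl)oxy]-1-formyl-5,5,8a-trimethyl-1,2,3,5,6,7,8,8a-octahydronaphthalene-2-carboxylate | O=C[C@@H]1[C@@H](C(=O)OC)CC(O[Si](C)(C)C(C)(C)C)=C2C(C)(C)CCC[C@@]12C
F3 | step 9 | methyl (1R,2S,4S,4aR,8aS)-1-ethenyl-4-hydroxy-5,5,8a-trimethyldecahydronaphthalene-2-carboxylate | C=C[C@@H]1[C@@H](C(=O)OC)C[C@H](O)[C@@H]2C(C)(C)CCC[C@@]12C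
A1 | alternative 1 | 2-(methoxycarbonyl)-5,5,8a-trimethyl-1,2,4a,5,6,7,8,8a-octahydronaphthalene-1-carboxylic acid (C5, C8, C9 and C10 configured as in 19) | OC(=O)[C@@H]1[C@@H](C(=O)OC)C=C[C@@H]2C(C)(C)CCC[C@@]12C
A2 | alternative 1 | methyl (2Z)-3-(4a,8,8-trimethyl-3-oxooctahydro-1H-isochromen-1-yl)prop-2-enoate (trans-fused lactone; acrylate equatorial, on the face of H5) | O=C1C[C@]2(C)CCCC(C)(C)[C@H]2[C@@H](O1)/C=C\C(=O)OC
A3 | alternative 2 | methyl 4-[(tert-butyldimethylsilyl)oxy]-1-formyl-5,5,8a-trimethyl-1,2,4a,5,6,7,8,8a-octahydronaphthalene-2-carboxylate (trans-fused; ester on C8 axial) | O=C[C@@H]1[C@H](C(=O)OC)C=C(O[Si](C)(C)C(C)(C)C)[C@@H]2C(C)(C)CCC[C@@]12C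
A4 | alternative 2 | methyl (2E,4Z,10E)-4-[(tert-butyldimethylsilyl)oxy]-6,6,10-trimethyl-12-oxododeca-2,4,10-trienoate | O=C/C=C(\C)CCCC(C)(C)/C=C(\O[Si](C)(C)C(C)(C)C)/C=C/C(=O)OC
A5 | alternative 3 | methyl 1-hydroxy-5,5,8a-trimethyl-3,5,6,7,8,8a-hexahydronaphthalene-2-carboxylate (C10 configured as in 19) | COC(=O)C1=C(O)[C@]2(C)CCCC(C)(C)C2=CC1
A6 | alternative 3 | 4,4,7a-trimethyl-2,4,5,6,7,7a-hexahydro-1H-inden-1-one (C10 configured as in 19) | O=C1CC=C2C(C)(C)CCC[C@@]12C
A7 | alternative 3 | methyl diazoacetate | COC(=O)C=[N+]=[N-]
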